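**Assumption:** (4R,6R)-actinol and dimethyl 3-methylglutarate are taken as catalogue chemicals; names use naphthalene locants (C-1 side-chain carbon, C-2 methylidene carbon, C-7 ester carbon, C-8a angular carbon).

## Retrosynthetic overview

1. Target ⇐ tert-butyl ester and free axial C-7 alcohol (acylated last); the exocyclic methylene comes from the C-2 ketone by Lombardo methylenation.
2. C-1 side-chain bond ⇐ α′-alkylation of a trans-fused bicyclic enone with a chiral C6 iodide; this is the union of the two branches, and the electrophile enters anti to the angular methyl.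
3. Ring B (the only ring made) ⇐ intramolecular aldol condensation of a methyl ketone onto an aldehyde; the trans fusion is fixed there while the ring-A carbonyl is sp2, and the C-7 carbinol follows by equatorial hydride delivery.
4. Ring A is bought as (4R,6R)-actinol; its carbinol steers a Saucy–Marbet Claisen rearrangement that builds the quaternary angular carbon.
5. Iodide ⇐ dimethyl 3-methylglutarate by enzymatic desymmetrisation. Ring order: A (chiral pool), then B (aldol).

## Route

### Core branch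

Step 1
Reactants: 1 (4R,6R)-4-hydroxy-2,2,6-trimethylcyclohexan-1-one (actinol)
Product: 2 (6R,8R)-4,4,8-trimethyl-1-oxaspiro[2.5]octan-6-ol (epimers at the spiro carbon)
Conditions: Me3S+ I− (3 eq), n-BuLi (3 eq), THF, −10 °C → rt; H2O
Reagents that add atoms: trimethylsulfonium iodide C[S+](C)C.[I-]
Why: Corey–Chaykovsky epoxidation, in which the small sulfonium ylide still adds to the hindered ketone; the spiro centre and the α-methyl centre are both erased in step 2.

Step 2
Reactants: 2 (6R,8R)-4,4,8-trimethyl-1-oxaspiro[2.5]octan-6-ol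
Product: 3 (1R)-4-(hydroxymethyl)-3,5,5-trimethylcyclohex-3-en-1-ol
Conditions: LiNEt2 (4 eq), Et2O–hexane, reflux; H2O
Reagents that add atoms: none
Why: Base-induced epoxide-to-allylic-alcohol isomerisation (syn β-elimination); the only β-hydrogen is the tertiary ring C–H, so the tetrasubstituted ring alkene forms and the carbinol centre is untouched.

Step 3
Reactants: 3 (1R)-4-(hydroxymethyl)-3,5,5-trimethylcyclohex-3-en-1-ol
Product: 4 1-[(1S,5S)-5-hydroxy-1,3,3-trimethyl-2-methylidenecyclohexyl]propan-2-one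
Conditions: 2-methoxypropene (excess), EtCO2H (cat.), xylene, 140 °C, sealed tube; then 1 M HCl, THF, rt
Reagents that add atoms: 2-methoxypropene COC(C)=C
Why: Saucy–Marbet (ketal) Claisen rearrangement, in which the [3,3] shift delivers the acetonyl carbon to the methyl-bearing alkene carbon on the face anti to the equatorial (transiently ketal-masked) ring oxygen, giving the quaternary centre with methyl cis to oxygen.

Step 4
Reactants: 4 1-[(1S,5S)-5-hydroxy-1,3,3-trimethyl-2-methylidenecyclohexyl]propan-2-one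
Product: 5 (1S,3R)-4-(hydroxymethyl)-3-(2-hydroxypropyl)-3,5,5-trimethylcyclohexan-1-ol (epimers at C-4 and at the side-chain carbinol)
Conditions: BH3·THF (excess), THF, 0 °C → rt; then NaOH, H2O2
Reagents that add atoms: hydrogen peroxide OO
Why: Anti-Markovnikov hydroboration–oxidation of the 1,1-disubstituted alkene (the ketone is reduced as well); both new centres are re-oxidised or equilibrated in step 5.

Step 5
Reactants: 5 (1S,3R)-4-(hydroxymethyl)-3-(2-hydroxypropyl)-3,5,5-trimethylcyclohexan-1-ol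
Product: 7 (4aR,8aS)-5,5,8a-trimethyl-4a,5,6,8a-tetrahydronaphthalene-2,7(1H,8H)-dione, via keto-aldehyde 6 (not isolated)
Conditions: (COCl)2, DMSO, CH2Cl2, −78 °C; Et3N, −78 → 0 °C; then DBU, 0 → 40 °C
Reagents that add atoms: none
Why: Triple Swern oxidation then intramolecular aldol condensation (methyl-ketone enolate onto the aldehyde, E1cB) closes ring B; the aldehyde α-centre epimerises under DBU, and with the ring-A carbonyl sp2 the trans-fused enone is expected to be favoured because the cis alternative must place the gem-dimethyl carbon axial on the new ring.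

Step 6
Reactants: 7 (4aR,8aS)-5,5,8a-trimethyl-4a,5,6,8a-tetrahydronaphthalene-2,7(1H,8H)-dione
Product: 8 (4aR,7S,8aS)-7-hydroxy-5,5,8a-trimethyl-4a,5,6,7,8,8a-hexahydronaphthalen-2(1H)-one
Conditions: NaBH4, MeOH–CH2Cl2 (1:1), −78 → −40 °C
Reagents that add atoms: none
Why: Chemoselective borohydride reduction of the saturated ketone beside the less electrophilic enone; the two syn-axial methyls block axial attack, so hydride enters equatorially and gives the axial alcohol cis to the angular methyl.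

### Side-chain branch

Step 7
Reactants: 9 dimethyl 3-methylpentanedioate
Product: 10 (3R)-5-methoxy-3-methyl-5-oxopentanoic acid
Conditions: pig liver esterase, pH 7 phosphate buffer–MeOH (4:1), −10 °C, pH-stat (1 M NaOH); then HCl
Reagents that add atoms: water O
Why: Enzymatic desymmetrisation of the prochiral diester, in which PLE hydrolyses one enantiotopic ester to the (R)-half-ester (recalled as about 95% ee) and so sets the side-chain methyl stereocentre.

Step 8
Reactants: 10 (3R)-5-methoxy-3-methyl-5-oxopentanoic acid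
Product: 11 1-tert-butyl 5-methyl (3S)-3-methylpentanedioate
Conditions: isobutene, H2SO4 (cat.), CH2Cl2, −20 °C → rt, pressure bottle
Reagents that add atoms: 2-methylpropene CC(C)=C
Why: Acid-catalysed addition of the carboxylic acid to isobutene masks the future terminal acid as a base-stable tert-butyl ester.

Step 9
Reactants: 11 1-tert-butyl 5-methyl (3S)-3-methylpentanedioate
Product: 12 (3S)-5-tert-butoxy-3-methyl-5-oxopentanoic acid
Conditions: LiOH·H2O (1.1 eq), THF–H2O, 0 °C; then cold dilute HCl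
Reagents that add atoms: lithium hydroxide [Li+].[OH-]
Why: Saponification selective for the unhindered methyl ester, since the tert-butyl ester resists hydroxide.

Step 10
Reactants: 12 (3S)-5-tert-butoxy-3-methyl-5-oxopentanoic acid
Product: 13 tert-butyl (3S)-5-hydroxy-3-methylpentanoate
Conditions: BH3·SMe2, THF, 0 °C → rt; MeOH quench
Reagents that add atoms: none
Why: Borane reduces the free carboxylic acid chemoselectively through its acyloxyborane and leaves the tert-butyl ester alone.

Step 11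
Reactants: 13 tert-butyl (3S)-5-hydroxy-3-methylpentanoate
Product: 14 tert-butyl (3S)-3-methyl-5-(methylsulfonyloxy)pentanoate
Conditions: MsCl, Et3N, CH2Cl2, 0 °C
Reagents that add atoms: methanesulfonyl chloride CS(=O)(=O)Cl
Why: Sulfonylation of the primary alcohol under non-acidic conditions that cannot trigger lactonisation.

Step 12
Reactants: 14 tert-butyl (3S)-3-methyl-5-(methylsulfonyloxy)pentanoate
Product: 15 tert-butyl (3R)-5-iodo-3-methylpentanoate
Conditions: NaI, acetone, reflux
Reagents that add atoms: sodium iodide [Na+].[I-]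
Why: Finkelstein SN2 displacement at the primary carbon; the descriptor changes only because iodine outranks the ester branch.

### Union and end game

Step 13
Reactants: 8 (4aR,7S,8aS)-7-hydroxy-5,5,8a-trimethyl-4a,5,6,7,8,8a-hexahydronaphthalen-2(1H)-one; 15 tert-butyl (3R)-5-iodo-3-methylpentanoate
Product: 16 tert-butyl (3S)-5-[(1R,4aR,7S,8aR)-7-hydroxy-5,5,8a-trimethyl-2-oxo-1,2,4a,5,6,7,8,8a-octahydronaphthalen-1-yl]-3-methylpentanoate
Conditions: LDA (2.2 eq), THF, −78 °C; 15 (1.5 eq), HMPA, −78 → −20 °C; H2O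
Reagents that add atoms: none
Why: Kinetic α′-deprotonation (after the alkoxide) gives the cross-conjugated lithium dienolate, and its SN2 alkylation occurs on the face opposite the axial angular methyl, so the side chain ends up trans to that methyl.

Step 14
Reactants: 16 tert-butyl (3S)-5-[(1R,4aR,7S,8aR)-7-hydroxy-5,5,8a-trimethyl-2-oxo-1,2,4a,5,6,7,8,8a-octahydronaphthalen-1-yl]-3-methylpentanoate
Product: 17 tert-butyl (3S)-5-[(1R,4aR,7S,8aR)-7-hydroxy-5,5,8a-trimethyl-2-oxodecahydronaphthalen-1-yl]-3-methylpentanoate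
Conditions: H2 (1 atm), Pd/C, EtOAc, rt
Reagents that add atoms: none
Why: Neutral catalytic hydrogenation saturates only the enone C=C, so the epimerisable α-ketone centre is not disturbed.

Step 15
Reactants: 17 tert-butyl (3S)-5-[(1R,4aR,7S,8aR)-7-hydroxy-5,5,8a-trimethyl-2-oxodecahydronaphthalen-1-yl]-3-methylpentanoate
Product: 18 tert-butyl (3S)-5-[(1S,4aR,7S,8aR)-7-hydroxy-5,5,8a-trimethyl-2-methylidenedecahydronaphthalen-1-yl]-3-methylpentanoate
Conditions: Zn, CH2Br2, TiCl4, THF (pre-aged reagent); 17, CH2Cl2, 0 °C → rt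
Reagents that add atoms: dibromomethane BrCBr
Why: Lombardo–Takai methylenation is non-basic, so the hindered ketone is converted without epimerising the adjacent centre, and the ester and free alcohol are tolerated.

Step 16
Reactants: 18 tert-butyl (3S)-5-[(1S,4aR,7S,8aR)-7-hydroxy-5,5,8a-trimethyl-2-methylidenedecahydronaphthalen-1-yl]-3-methylpentanoate
Product: 19 tert-butyl (3S)-3-methyl-5-[(1S,4aR,7S,8aR)-5,5,8a-trimethyl-2-methylidene-7-(3-methylbutanoyloxy)decahydronaphthalen-1-yl]pentanoate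
Conditions: (i-BuCO)2O, DMAP, Et3N, CH2Cl2, 40 °C
Reagents that add atoms: 3-methylbutanoic anhydride CC(C)CC(=O)OC(=O)CC(C)C
Why: DMAP-catalysed acylation of the hindered axial alcohol proceeds with retention at carbon.

Step 17
Reactants: 19 tert-butyl (3S)-3-methyl-5-[(1S,4aR,7S,8aR)-5,5,8a-trimethyl-2-methylidene-7-(3-methylbutanoyloxy)decahydronaphthalen-1-yl]pentanoate
Product: 20 (3S)-3-methyl-5-[(1S,4aR,7S,8aR)-5,5,8a-trimethyl-2-methylidene-7-(3-methylbutanoyloxy)decahydronaphthalen-1-yl]pentanoic acid (CNP0168901.1)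
Conditions: TMSOTf, 2,6-lutidine, CH2Cl2, 0 °C; then H2O
Reagents that add atoms: none
Why: Silyl-triflate-mediated tert-butyl ester cleavage (loss of isobutene) under buffered aprotic conditions spares the exocyclic alkene and the secondary isovalerate.

## Compound list

1 | (4R,6R)-4-hydroxy-2,2,6-trimethylcyclohexan-1-one | O=C1C(C)(C)C[C@H](O)C[C@H]1C | starting material
2 | (6R,8R)-4,4,8-trimethyl-1-oxaspiro[2.5]octan-6-ol (spiro epimers) | C1OC12C(C)(C)C[C@H](O)C[C@H]2C | intermediate
3 | (1R)-4-(hydroxymethyl)-3,5,5-trimethylcyclohex-3-en-1-ol | OCC1=C(C)C[C@@H](O)CC1(C)C | intermediate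
4 | 1-[(1S,5S)-5-hydroxy-1,3,3-trimethyl-2-methylidenecyclohexyl]propan-2-one | C=C1C(C)(C)C[C@H](O)C[C@@]1(C)CC(C)=O | intermediate
5 | (1S,3R)-4-(hydroxymethyl)-3-(2-hydroxypropyl)-3,5,5-trimethylcyclohexan-1-ol (epimer mixture) | OCC1C(C)(C)C[C@H](O)C[C@@]1(C)CC(C)O | intermediate
6 | (6R)-2,2,6-trimethyl-4-oxo-6-(2-oxopropyl)cyclohexane-1-carbaldehyde (C-1 epimerising) | O=CC1C(C)(C)CC(=O)C[C@@]1(C)CC(C)=O | intermediate
7 | (4aR,8aS)-5,5,8a-trimethyl-4a,5,6,8a-tetrahydronaphthalene-2,7(1H,8H)-dione | O=C1C=C[C@@H]2C(C)(C)CC(=O)C[C@@]2(C)C1 | intermediate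
8 | (4aR,7S,8aS)-7-hydroxy-5,5,8a-trimethyl-4a,5,6,7,8,8a-hexahydronaphthalen-2(1H)-one | O=C1C=C[C@@H]2C(C)(C)C[C@H](O)C[C@@]2(C)C1 | intermediate
9 | dimethyl 3-methylpentanedioate | COC(=O)CC(C)CC(=O)OC | starting material
10 | (3R)-5-methoxy-3-methyl-5-oxopentanoic acid | COC(=O)C[C@H](C)CC(=O)O | intermediate
11 | 1-tert-butyl 5-methyl (3S)-3-methylpentanedioate | COC(=O)C[C@H](C)CC(=O)OC(C)(C)C | intermediate
12 | (3S)-5-tert-butoxy-3-methyl-5-oxopentanoic acid | OC(=O)C[C@H](C)CC(=O)OC(C)(C)C | intermediate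
13 | tert-butyl (3S)-5-hydroxy-3-methylpentanoate | OCC[C@H](C)CC(=O)OC(C)(C)C | intermediate
14 | tert-butyl (3S)-3-methyl-5-(methylsulfonyloxy)pentanoate | CS(=O)(=O)OCC[C@H](C)CC(=O)OC(C)(C)C | intermediate
15 | tert-butyl (3R)-5-iodo-3-methylpentanoate | ICC[C@H](C)CC(=O)OC(C)(C)C | intermediate
16 | tert-butyl (3S)-5-[(1R,4aR,7S,8aR)-7-hydroxy-5,5,8a-trimethyl-2-oxo-1,2,4a,5,6,7,8,8a-octahydronaphthalen-1-yl]-3-methylpentanoate | O=C1C=C[C@@H]2C(C)(C)C[C@H](O)C[C@@]2(C)[C@H]1CC[C@H](C)CC(=O)OC(C)(C)C | intermediate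
17 | tert-butyl (3S)-5-[(1R,4aR,7S,8aR)-7-hydroxy-5,5,8a-trimethyl-2-oxodecahydronaphthalen-1-yl]-3-methylpentanoate | O=C1CC[C@@H]2C(C)(C)C[C@H](O)C[C@@]2(C)[C@H]1CC[C@H](C)CC(=O)OC(C)(C)C | intermediate
18 | tert-butyl (3S)-5-[(1S,4aR,7S,8aR)-7-hydroxy-5,5,8a-trimethyl-2-methylidenedecahydronaphthalen-1-yl]-3-methylpentanoate | C=C1CC[C@@H]2C(C)(C)C[C@H](O)C[C@@]2(C)[C@H]1CC[C@H](C)CC(=O)OC(C)(C)C | intermediate
19 | tert-butyl (3S)-3-methyl-5-[(1S,4aR,7S,8aR)-5,5,8a-trimethyl-2-methylidene-7-(3-methylbutanoyloxy)decahydronaphthalen-1-yl]pentanoate | C=C1CC[C@@H]2C(C)(C)C[C@H](OC(=O)CC(C)C)C[C@@]2(C)[C@H]1CC[C@H](C)CC(=O)OC(C)(C)C | intermediate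
20 | (3S)-3-methyl-5-[(1S,4aR,7S,8aR)-5,5,8a-trimethyl-2-methylidene-7-(3-methylbutanoyloxy)decahydronaphthalen-1-yl]pentanoic acid | C=C1CC[C@@H]2C(C)(C)C[C@H](OC(=O)CC(C)C)C[C@@]2(C)[C@H]1CC[C@H](C)CC(=O)O | target

## Step count and risks

Total step count: 17. Longest linear sequence: 11 (steps 1–6 and 13–17; the side-chain branch, steps 7–12 then 13–17, is also 11).

Step 5 (ring fusion in the aldol closure). The fallback sets out from 5 and comes back at 7. If the Swern/DBU sequence gives mainly the cis-fused epimer (4aS,8aS)-5,5,8a-trimethyl-4a,5,6,8a-tetrahydronaphthalene-2,7(1H,8H)-dione F1, the fusion is set by hydrogenation instead of equilibration. The F1/7 mixture is deconjugated (KOt-Bu, t-BuOH, then AcOH at −78 °C; kinetic α-protonation of the extended dienolate) to (8aR)-5,5,8a-trimethyl-3,5,6,8a-tetrahydronaphthalene-2,7(1H,8H)-dione F2, which has no ring-fusion hydrogen. Hydrogenation (H2, 4 bar, Pd/C, EtOAc–AcOH) adds anti to the angular methyl and gives (4aR,8aR)-5,5,8a-trimethyloctahydronaphthalene-2,7(1H,3H)-dione F3. LDA/TMSCl at −78 °C enolises the only non-neopentyl α-methylene to give (4aR,8aR)-4,4,8a-trimethyl-7-[(trimethylsilyl)oxy]-3,4,4a,5,8,8a-hexahydronaphthalen-2(1H)-one F4, and Saegusa–Ito oxidation (Pd(OAc)2, MeCN) returns 7.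

Step 6 (saturated ketone versus enone). The fallback sets out from 7 and comes back at 8. Both carbonyls are reduced under Luche conditions (NaBH4, CeCl3·7H2O, MeOH, 0 °C), with the same equatorial delivery at the ring-A ketone, to (2S,4aR,8aS)-4,4,8a-trimethyl-1,2,3,4,4a,7,8,8a-octahydronaphthalene-2,7-diol F5. MnO2 (CH2Cl2, rt) then re-oxidises only the allylic alcohol and gives 8.

Step 13 (SN2 alkylation of a neopentyl-type enolate). The fallback sets out from 8 and 13 and comes back at 16. Dess–Martin oxidation of 13 gives tert-butyl (3S)-3-methyl-5-oxopentanoate F6. The lithium dienolate of 8 (LDA, 2.2 eq, −78 °C) adds to it in a fast aldol addition on the same anti-to-methyl face and gives tert-butyl (3S)-5-hydroxy-5-[(4aR,7S,8aR)-7-hydroxy-5,5,8a-trimethyl-2-oxo-1,2,4a,5,6,7,8,8a-octahydronaphthalen-1-yl]-3-methylpentanoate F7. Thiocarbonyldiimidazole acylates the unhindered new carbinol to give its O-(imidazol-1-ylcarbonothioyl) derivative F8, and Bu3SnH/AIBN (toluene, 80 °C, Barton–McCombie) removes that oxygen without touching the ring stereocentre, giving 16.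

## Further compounds

F1 | step 5 | (4aS,8aS)-5,5,8a-trimethyl-4a,5,6,8a-tetrahydronaphthalene-2,7(1H,8H)-dione | O=C1C=C[C@H]2C(C)(C)CC(=O)C[C@@]2(C)C1
F2 | step 5 | (8aR)-5,5,8a-trimethyl-3,5,6,8a-tetrahydronaphthalene-2,7(1H,8H)-dione | O=C1CC=C2C(C)(C)CC(=O)C[C@@]2(C)C1
F3 | step 5 | (4aR,8aR)-5,5,8a-trimethyloctahydronaphthalene-2,7(1H,3H)-dione | O=C1CC[C@@H]2C(C)(C)CC(=O)C[C@@]2(C)C1
F4 | step 5 | (4aR,8aR)-4,4,8a-trimethyl-7-[(trimethylsilyl)oxy]-3,4,4a,5,8,8a-hexahydronaphthalen-2(1H)-one | C[Si](C)(C)OC1=CC[C@@H]2C(C)(C)CC(=O)C[C@@]2(C)C1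
F5 | step 6 | (2S,4aR,8aS)-4,4,8a-trimethyl-1,2,3,4,4a,7,8,8a-octahydronaphthalene-2,7-diol (C-7 epimers) | OC1C=C[C@@H]2C(C)(C)C[C@H](O)C[C@@]2(C)C1
F6 | step 13 | tert-butyl (3S)-3-methyl-5-oxopentanoate | O=CC[C@H](C)CC(=O)OC(C)(C)C
F7 | step 13 | tert-butyl (3S)-5-hydroxy-5-[(4aR,7S,8aR)-7-hydroxy-5,5,8a-trimethyl-2-oxo-1,2,4a,5,6,7,8,8a-octahydronaphthalen-1-yl]-3-methylpentanoate (ring C-1 as in 16; carbinol epimers) | O=C1C=C[C@@H]2C(C)(C)C[C@H](O)C[C@@]2(C)[C@H]1C(O)C[C@H](C)CC(=O)OC(C)(C)C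
F8 | step 13 | O-(imidazol-1-ylcarbonothioyl) derivative of F7 at the side-chain carbinol | O=C1C=C[C@@H]2C(C)(C)C[C@H](O)C[C@@]2(C)[C@H]1C(OC(=S)n1ccnc1)C[C@H](C)CC(=O)OC(C)(C)C
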